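Compound numbers are those of the steps and of the compound list below.

## Analysis of the target

Cladonaphchrom A (14) is a chroman: a pyran ring (O1, C2, C3, C4) fused to a phenol ring (C4a to C8a) that carries a free hydroxyl at C5. C2 bears a methyl group and C4 a 4,5-dimethoxynaphthalen-1-yl group bonded through its C1'. The two stereocentres, C2 (R) and C4 (S), are 1,3-related across the pyran ring, with methyl and naphthyl trans. C4 is a doubly benzylic methine wedged between the C5 hydroxyl and the peri hydrogen at C8' of the naphthalene, so the C4–C1' bond is hindered and C4 keeps no functional group by which it could be corrected later. The peri-dimethoxynaphthalene is very electron-rich (C8', para to a methoxy group, is nucleophilic), so strong oxidants, strong electrophiles and long-lived cations near it are to be avoided; the free phenol and the benzylic C2–O bond are the other sensitive points. The difficulty is to fix the absolute configuration of a diaryl-type methine and then the trans relationship to a remote methyl-bearing centre that has no neighbouring handle. The feature used is that C4 is bonded to exactly three carbons, C1', C4a and C3. C4 can therefore be the carbonyl carbon of a naphthaldehyde, and C4a with its oxygenated neighbours C5 and C8a is C2 of cyclohexane-1,3-dione. C3 and C2 are the two carbons of a vinyl ether, which leaves C2 at the aldehyde oxidation level for a late methyl addition.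

## Retrosynthetic reasoning

**14 to 13.** The C5 phenol is masked as its acetate. A free phenol would consume the methyl donor that makes the C2–CH3 bond, and an aryl acetate comes off under conditions that touch nothing else.

**13 to 12.** The C2–CH3 bond is cut. A methyl nucleophile adding to the cyclic oxocarbenium ion from anomeric acetate 12 should enter anti to the C4 naphthyl, which is the trans relationship of the target. The reverse order (methyl at the ketone level, then hydride) would deliver hydride anti and leave the methyl cis, so C2 must stay at the aldehyde level until this point. The forward reaction has to ionise only the exocyclic C2–O bond and control the face of attack.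

**12 to 11 to 10.** The anomeric acetate is traced through lactol 11 to ethyl acetal 10. In 10 the ring oxygen is an aryloxy group and the better leaving group, so direct Lewis-acid substitution would tend to open the ring; exchange to an acetate reverses that preference. What is gained is that 10 is simply the aromatised form of a hetero-Diels–Alder adduct.

**10 to 9 to 8 to 7.** The phenol ring is taken back by two hydrogens to the cyclohexenone of 7, through dienone 9 and silyl dienol ether 8. The 1,3-oxygen pattern O1/C5–OH is that of a 1,3-dione, and at the dione level C4a can first act as a nucleophilic carbon and then be part of an oxadiene. A resorcinol could not do this without regiochemical ambiguity or a preformed benzhydrol. The forward sequence must enolise at C6 selectively and dehydrogenate without harming the acetal or the naphthalene.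

**7 to 6 and 5, then 6 to 3 and 4.** This is the key disconnection. Retro-[4+2] cleavage of C3–C4 and O1–C2 gives oxadiene 6 and ethyl vinyl ether 5; retro-Knoevenagel cleavage of C4=C4a gives aldehyde 3 and dione 4. All bonds to C4 except C4–C1' are made in one flask, the pyran ring and the C4 stereocentre arise together, and the two carbonyl groups of 4 are equivalent, so no regioisomer is possible. The forward reaction must differentiate the faces of 6 with a chiral Brønsted acid and outrun addition of a second dione.

**3 to 1.** The C1'–CHO bond is cut: formylation of 1 para to a methoxy group, through iminium salt 2. The naphthalene is bought with both methyl ethers in place.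

## Alternatives that were turned down

**Alternative 1:** The naphthalene ring that carries the chroman is disconnected at C4'–C4a' and C1'–C8a'. Forward, fluoride-released 3-methoxybenzyne A3 adds across C2 and C5 of silyloxyfuran A2, which already bears the finished chroman, to give the 1,4-epoxy adduct A1.
- For it: the nucleophilic furan terminus and the polarised aryne should combine with the regiochemistry needed, and the two peri oxygens arrive differentiated. On that point it is stronger than the chosen route, which cannot tell the two methoxy groups apart.
- Against it: in 14 both oxygens are methyl ethers, so the differentiation buys nothing. The oxygen bridge of A1 must still be removed reductively and the freed oxygen methylated. Above all, A2 must contain both chroman stereocentres before the key step, so the stereochemical problem is moved to an earlier, unsolved stage.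
- Comparison: the chosen route buys the naphthalene as 1 and spends its key step on C4 instead.

**Alternative 2:** The second naphthalene ring is disconnected at C5'–C4a'. Forward, butenoic acid A5 is heated under acylating, dehydrating conditions to form dienylketene A6, whose 6π-electrocyclisation and acylation give naphthyl acetate A4.
- For it: only one ortho position is free, so ring closure is regiochemically unambiguous; the chemistry is thermal and catalyst-free; the C5' oxygen again arrives differentiated.
- Against it: the alkene of A5 must isomerise to the Z geometry of A6 before closure. A4 still needs acetate-to-methyl exchange and debenzylation. A5 is a stereodefined chroman carrying a 1,2,4-trisubstituted benzene with a side chain ortho to the hindered C4 attachment, so the sequence is long and linear and leaves C2 and C4 unaddressed.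
- Comparison: it is more predictable in the ring-forming step itself, but far poorer in step economy than a one-step formylation of 1.

**Alternative 3:** O1–C8a, C4–C4a, C3–C4 and O1–C2 are all cut. Forward, 3-(benzyloxy)benzyne A8 inserts into the C=O of aldehyde 3 to give ortho-quinone methide A9, which adds chiral vinyl ether A10 by [4+2] to give acetal A7.
- For it: it uses the same aldehyde 3 and delivers the chroman already aromatic, so steps 3 and 4 of the chosen route are saved. Auxiliary control of enol-ether additions to ortho-quinone methides has closer precedent than the catalytic control proposed here. On length and on precedent for stereocontrol this alternative is the stronger one.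
- Against it: four bonds must form from two transient species. A9 can be intercepted by a second molecule of A8, and A8 can react with A10 directly. The cycloaddition runs uncatalysed at the temperature of aryne generation, on a short-lived diene of uncontrolled geometry. The auxiliary is stoichiometric and the benzyl ether costs a final hydrogenolysis.
- Comparison: the chosen route offers closed-shell, storable components, an oxadiene (6) formed under equilibrium as the only electrophile present, and catalytic chirality. The price is two redox steps and an untested enantioselective step.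

Key step: step 2

Assumptions: 11 and 12 are used as C2-epimer mixtures, since both epimers ionise to the same oxocarbenium ion in step 7. Which antipode of the phosphoric acid leads to (4S) must be settled in the first run.

## Route

Step 1
Reactants: 1 1,8-dimethoxynaphthalene
Product: 3 4,5-dimethoxy-1-naphthaldehyde, via aryliminium chloride 2 (not isolated)
Conditions: POCl3, DMF, 0 → 70 °C; then H2O
Reagents that add atoms: N,N-dimethylformamide CN(C)C=O (formyl carbon); water O (aldehyde oxygen); phosphoryl chloride O=P(Cl)(Cl)Cl (chloride counter-ion of 2 only)
Why: Vilsmeier–Haack formylation: the chloroiminium electrophile attacks the α-position para to a methoxy group, which is more activated and less hindered than the ortho β-position, and the two rings of 1 are equivalent, so one para aldehyde should result after hydrolysis of 2.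

Step 2
Reactants: 3 4,5-dimethoxy-1-naphthaldehyde; 4 cyclohexane-1,3-dione; 5 ethyl vinyl ether
Product: 7 (2R,4S)-4-(4,5-dimethoxynaphthalen-1-yl)-2-ethoxy-2,3,4,6,7,8-hexahydro-5H-chromen-5-one (2,4-cis), via arylidene dione 6 (not isolated)
Conditions: 3,3'-bis(2,4,6-triisopropylphenyl)-1,1'-binaphthyl-2,2'-diyl hydrogen phosphate (10 mol %, antipode chosen for 4S), 5 (10 equiv), slow addition of 4, 4 Å molecular sieves, toluene, 0 °C → rt
Reagents that add atoms: none
Why: Proposed new method: acid-promoted Knoevenagel condensation of 3 with the enol of 4 gives the 1-oxadiene 6, whose exocyclic C=C is locked s-cis to both ring carbonyls; the phosphoric acid hydrogen-bonds to one carbonyl, lowers the LUMO, and the electron-rich alkene 5 adds in an inverse-electron-demand oxa-[4+2] cycloaddition in which C3–C4 forms ahead of O1–C2. The closest known reaction type is the amine-salt-catalysed three-component domino Knoevenagel/hetero-Diels–Alder reaction of cyclic 1,3-diones, aldehydes and enol ethers, which is racemic, together with phosphoric-acid-controlled [4+2] additions to ortho-quinone methides, of which 6 is the non-aromatic counterpart. The dihydropyran ring is closed by intermolecular [4+2] cycloaddition; in the stepwise limit the second bond is a 6-exo-trig attack of the enol oxygen on the ethoxycarbenium carbon. C4 is set by the chiral phosphate, which shields one face of the acid-bound oxadiene, so the antipode of the acid decides between (4S) and (4R); C2 follows from the endo orientation of the ethoxy group and is erased in steps 5 to 7. Regiochemistry needs nothing beyond the polarity of the partners (nucleophilic CH2 of 5 to electrophilic C4) and the equivalence of the two carbonyl groups of 4. Chemoselectivity against Michael addition of a second molecule of 4 to 6 rests on the large excess of 5, on feeding 4 slowly, and on the reversibility of that addition for a donor-substituted arylidene; the sieves take up the water of condensation so that 5 is not hydrolysed. The donor effect of the naphthyl group also slows the uncatalysed cycloaddition, which is what should let the acid-bound pathway dominate.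

Step 3
Reactants: 7 (2R,4S)-4-(4,5-dimethoxynaphthalen-1-yl)-2-ethoxy-2,3,4,6,7,8-hexahydro-5H-chromen-5-one
Product: 8 (2R,4S)-4-(4,5-dimethoxynaphthalen-1-yl)-2-ethoxy-5-(trimethylsilyloxy)-3,4,7,8-tetrahydro-2H-chromene
Conditions: Me3SiCl, LiN(iPr)2, THF, −78 °C (Me3SiCl present from the start); non-aqueous work-up, used crude
Reagents that add atoms: chlorotrimethylsilane C[Si](C)(C)Cl
Why: Silyl enol ether formation under kinetic control: the amide base deprotonates the vinylogous ester at the α'-methylene C6 rather than at the γ-position C8, and the enolate is trapped on oxygen as it forms. The acetal, the aryl ethers and the non-acidic C4–H are untouched, so neither stereocentre is at risk.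

Step 4
Reactants: 8 (2R,4S)-4-(4,5-dimethoxynaphthalen-1-yl)-2-ethoxy-5-(trimethylsilyloxy)-3,4,7,8-tetrahydro-2H-chromene
Product: 10 (2R,4S)-4-(4,5-dimethoxynaphthalen-1-yl)-2-ethoxychroman-5-ol, via dienone tautomer 9 (not isolated)
Conditions: Pd(OAc)2 (1.1 equiv), MeCN, rt
Reagents that add atoms: none
Why: Saegusa–Ito dehydrogenation: palladation of the silyl enol ether at C6 and β-hydride elimination from C7 give the cross-conjugated dienone 9, the keto tautomer of a phenol, which enolises at once to 10. The medium is neutral to weakly acidic, so the acetal and the electron-rich naphthalene should survive.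

Step 5
Reactants: 10 (2R,4S)-4-(4,5-dimethoxynaphthalen-1-yl)-2-ethoxychroman-5-ol
Product: 11 (4S)-4-(4,5-dimethoxynaphthalen-1-yl)chromane-2,5-diol (C2 epimers)
Conditions: 1 M aq. HCl, THF, 0 °C → rt
Reagents that add atoms: water O
Why: Acid-catalysed acetal hydrolysis: whichever C–O bond ionises first, water returns the six-membered lactol, which is favoured over the open hydroxy aldehyde, and closure on either of the two equivalent phenolic oxygens gives the same compound. C4 has no acidic or ionisable bond under these conditions.

Step 6
Reactants: 11 (4S)-4-(4,5-dimethoxynaphthalen-1-yl)chromane-2,5-diol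
Product: 12 (4S)-4-(4,5-dimethoxynaphthalen-1-yl)chromane-2,5-diyl diacetate (C2 epimers)
Conditions: Ac2O, pyridine, 4-(dimethylamino)pyridine (cat.), CH2Cl2, 0 °C → rt
Reagents that add atoms: acetic anhydride CC(=O)OC(C)=O
Why: Nucleophile-catalysed O-acetylation of the phenol and of the lactol hydroxyl. The anomeric acetate is the leaving group for step 7 and the aryl acetate keeps the phenol from consuming the aluminium reagent.

Step 7
Reactants: 12 (4S)-4-(4,5-dimethoxynaphthalen-1-yl)chromane-2,5-diyl diacetate
Product: 13 (2R,4S)-4-(4,5-dimethoxynaphthalen-1-yl)-2-methylchroman-5-yl acetate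
Conditions: AlMe3 (4 equiv), CH2Cl2, −78 → 0 °C; then aq. potassium sodium tartrate
Reagents that add atoms: trimethylaluminium C[Al](C)C
Why: Lewis-acid-mediated substitution of an anomeric acetate by an organoaluminium reagent: AlMe3 ionises the C2 acetate to the cyclic oxocarbenium ion and transfers a methyl group to it. In the half-chair cation the C4 naphthyl is held pseudoaxial by the peri acetoxy group at C5 and covers one face of C2, so methyl should enter anti to it and set the 2,4-trans (2R) centre. An acetate is used because it ionises exocyclically, whereas ethyl acetal 10 would tend to open the ring by loss of the phenoxide.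

Step 8
Reactants: 13 (2R,4S)-4-(4,5-dimethoxynaphthalen-1-yl)-2-methylchroman-5-yl acetate
Product: 14 (2R,4S)-4-(4,5-dimethoxynaphthalen-1-yl)-2-methylchroman-5-ol (Cladonaphchrom A)
Conditions: K2CO3 (0.2 equiv), MeOH, 0 °C → rt
Reagents that add atoms: none
Why: Base-catalysed methanolysis of the aryl acetate; the chroman ether, the methyl ethers and both stereocentres are inert to these conditions.

## Compound list

1 | 1,8-dimethoxynaphthalene | COc1cccc2cccc(OC)c12 | starting material
2 | N-[(4,5-dimethoxynaphthalen-1-yl)methylidene]-N-methylmethanaminium chloride | COc1cccc2c(C=[N+](C)C)ccc(OC)c12.[Cl-] | intermediate (not isolated)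
3 | 4,5-dimethoxy-1-naphthaldehyde | COc1cccc2c(C=O)ccc(OC)c12 | intermediate
4 | cyclohexane-1,3-dione | O=C1CCCC(=O)C1 | starting material
5 | ethyl vinyl ether (ethoxyethene) | C=COCC | starting material
6 | 2-[(4,5-dimethoxynaphthalen-1-yl)methylidene]cyclohexane-1,3-dione | COc1cccc2c(C=C3C(=O)CCCC3=O)ccc(OC)c12 | intermediate (not isolated)
7 | (2R,4S)-4-(4,5-dimethoxynaphthalen-1-yl)-2-ethoxy-2,3,4,6,7,8-hexahydro-5H-chromen-5-one (2,4-cis) | COc1cccc2c([C@@H]3C[C@H](OCC)OC4=C3C(=O)CCC4)ccc(OC)c12 | intermediate
8 | (2R,4S)-4-(4,5-dimethoxynaphthalen-1-yl)-2-ethoxy-5-(trimethylsilyloxy)-3,4,7,8-tetrahydro-2H-chromene | COc1cccc2c([C@@H]3C[C@H](OCC)OC4=C3C(O[Si](C)(C)C)=CCC4)ccc(OC)c12 | intermediate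
9 | (2R,4S)-4-(4,5-dimethoxynaphthalen-1-yl)-2-ethoxy-2,3,4,8-tetrahydro-5H-chromen-5-one | COc1cccc2c([C@@H]3C[C@H](OCC)OC4=C3C(=O)C=CC4)ccc(OC)c12 | intermediate (not isolated)
10 | (2R,4S)-4-(4,5-dimethoxynaphthalen-1-yl)-2-ethoxychroman-5-ol | COc1cccc2c([C@@H]3C[C@H](OCC)Oc4cccc(O)c43)ccc(OC)c12 | intermediate
11 | (4S)-4-(4,5-dimethoxynaphthalen-1-yl)chromane-2,5-diol (C2 epimers) | COc1cccc2c([C@@H]3CC(O)Oc4cccc(O)c43)ccc(OC)c12 | intermediate
12 | (4S)-4-(4,5-dimethoxynaphthalen-1-yl)chromane-2,5-diyl diacetate (C2 epimers) | COc1cccc2c([C@@H]3CC(OC(C)=O)Oc4cccc(OC(C)=O)c43)ccc(OC)c12 | intermediate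
13 | (2R,4S)-4-(4,5-dimethoxynaphthalen-1-yl)-2-methylchroman-5-yl acetate | COc1cccc2c([C@@H]3C[C@@H](C)Oc4cccc(OC(C)=O)c43)ccc(OC)c12 | intermediate
14 | (2R,4S)-4-(4,5-dimethoxynaphthalen-1-yl)-2-methylchroman-5-ol (Cladonaphchrom A) | COc1cccc2c([C@@H]3C[C@@H](C)Oc4cccc(O)c43)ccc(OC)c12 | target

## Step count and risk

Total step count: 8. Longest linear sequence: 8 steps, from 1 to 14.

**Step 2 (key step).** Enantiofacial discrimination may be low, because the acid holds the oxadiene by a single hydrogen bond and the acidic dione 4 can promote an unselective background reaction. The cycloaddition of the donor-stabilised oxadiene may also be slow, which gives time for Michael addition of 4 to 6 and for acid-promoted loss of 5. A more acidic phosphoramide analogue of the same acid, again as the enantiomer giving (4S), is the first variation within the strategy.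

The fallback uses known iminium catalysis and sets out from 3 and 4. Wittig homologation of 3 with (triphenylphosphoranylidene)acetaldehyde should give (E)-3-(4,5-dimethoxynaphthalen-1-yl)prop-2-enal F1. Michael addition of 4 to F1 under (S)-2-[diphenyl(trimethylsilyloxy)methyl]pyrrolidine catalysis, with spontaneous hemiacetalisation, should give the lactol (4S)-4-(4,5-dimethoxynaphthalen-1-yl)-2-hydroxy-2,3,4,6,7,8-hexahydro-5H-chromen-5-one F2. By the usual shielding model the (S)-catalyst leads to (4S); this sense is to be confirmed. Acid-catalysed acetalisation with ethanol turns F2 into 7 together with its C2 epimer (2S,4S)-4-(4,5-dimethoxynaphthalen-1-yl)-2-ethoxy-2,3,4,6,7,8-hexahydro-5H-chromen-5-one F3. The mixture is put through the operations of steps 3 to 5, F3 passing through the (2S,4S) silyl dienol ether F4, the (2S,4S) dienone F5 and the (2S,4S) phenol acetal F6. Both series converge on 11, where the route is rejoined.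

**Step 4.** Dehydrogenation may stop short through protonolysis of the palladium enolate back to 7, hydrolysis of the moisture-sensitive 8 before palladation, or partial γ-deprotonation in step 3. The fallback sets out from 7: enolate sulfinylation with LiN(iPr)2 and methyl benzenesulfinate should give (2R,4S)-4-(4,5-dimethoxynaphthalen-1-yl)-2-ethoxy-6-(phenylsulfinyl)-2,3,4,6,7,8-hexahydro-5H-chromen-5-one F7. Thermal syn-elimination of the sulfoxide (toluene, Na2CO3, 110 °C) then passes through 9 and returns to the route at 10.

**Step 6.** Under basic acylation the lactol may ring-open and be acylated on the freed phenoxide, so that no anomeric acetate forms. The fallback sets out from 10 and avoids the free lactol. Acetylation of the phenol gives (2R,4S)-4-(4,5-dimethoxynaphthalen-1-yl)-2-ethoxychroman-5-yl acetate F8. Exchange of the ethoxy group with benzenesulfinic acid and CaCl2 in CH2Cl2 gives the anomeric sulfone (4S)-4-(4,5-dimethoxynaphthalen-1-yl)-2-(phenylsulfonyl)chroman-5-yl acetate F9. Displacement with ZnMe2 and ZnBr2 in THF, through the same oxocarbenium ion, returns to the route at 13.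

**Step 7.** Facial selectivity may be eroded if methyl is delivered within the ion pair from both anomers. The cation may also be captured intramolecularly by the nucleophilic C8' of the naphthalene (Friedel–Crafts closure of a six-membered ring), or lose a C3 proton. Attack of the reagent on the aryl acetate would be harmless. The fallback sets out from 11 and replaces cation capture by an SN2 ring closure. Excess MeMgBr adds to the open hydroxy aldehyde form to give 2-[(1S)-1-(4,5-dimethoxynaphthalen-1-yl)-3-hydroxybutyl]benzene-1,3-diol F10 as both carbinol epimers. Mitsunobu etherification (PPh3, diisopropyl azodicarboxylate) closes either equivalent phenol onto the carbinol with inversion. This gives 14 together with its C2 epimer (2S,4S)-4-(4,5-dimethoxynaphthalen-1-yl)-2-methylchroman-5-ol F11, and the two are separated by chromatography. This fallback secures material at the cost of stereocontrol at C2.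

## Further compounds

F1 | step 2 | (E)-3-(4,5-dimethoxynaphthalen-1-yl)prop-2-enal | COc1cccc2c(/C=C/C=O)ccc(OC)c12
F2 | step 2 | (4S)-4-(4,5-dimethoxynaphthalen-1-yl)-2-hydroxy-2,3,4,6,7,8-hexahydro-5H-chromen-5-one (C2 epimers) | COc1cccc2c([C@@H]3CC(O)OC4=C3C(=O)CCC4)ccc(OC)c12
F3 | step 2 | (2S,4S)-4-(4,5-dimethoxynaphthalen-1-yl)-2-ethoxy-2,3,4,6,7,8-hexahydro-5H-chromen-5-one | COc1cccc2c([C@@H]3C[C@@H](OCC)OC4=C3C(=O)CCC4)ccc(OC)c12
F4 | step 2 | (2S,4S)-4-(4,5-dimethoxynaphthalen-1-yl)-2-ethoxy-5-(trimethylsilyloxy)-3,4,7,8-tetrahydro-2H-chromene | COc1cccc2c([C@@H]3C[C@@H](OCC)OC4=C3C(O[Si](C)(C)C)=CCC4)ccc(OC)c12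
F5 | step 2 | (2S,4S)-4-(4,5-dimethoxynaphthalen-1-yl)-2-ethoxy-2,3,4,8-tetrahydro-5H-chromen-5-one | COc1cccc2c([C@@H]3C[C@@H](OCC)OC4=C3C(=O)C=CC4)ccc(OC)c12
F6 | step 2 | (2S,4S)-4-(4,5-dimethoxynaphthalen-1-yl)-2-ethoxychroman-5-ol | COc1cccc2c([C@@H]3C[C@@H](OCC)Oc4cccc(O)c43)ccc(OC)c12
F7 | step 4 | (2R,4S)-4-(4,5-dimethoxynaphthalen-1-yl)-2-ethoxy-6-(phenylsulfinyl)-2,3,4,6,7,8-hexahydro-5H-chromen-5-one (epimers at C6 and sulfur) | COc1cccc2c([C@@H]3C[C@H](OCC)OC4=C3C(=O)C(S(=O)c5ccccc5)CC4)ccc(OC)c12
F8 | step 6 | (2R,4S)-4-(4,5-dimethoxynaphthalen-1-yl)-2-ethoxychroman-5-yl acetate | COc1cccc2c([C@@H]3C[C@H](OCC)Oc4cccc(OC(C)=O)c43)ccc(OC)c12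
F9 | step 6 | (4S)-4-(4,5-dimethoxynaphthalen-1-yl)-2-(phenylsulfonyl)chroman-5-yl acetate (C2 epimers) | COc1cccc2c([C@@H]3CC(S(=O)(=O)c5ccccc5)Oc4cccc(OC(C)=O)c43)ccc(OC)c12
F10 | step 7 | 2-[(1S)-1-(4,5-dimethoxynaphthalen-1-yl)-3-hydroxybutyl]benzene-1,3-diol (C3 epimers) | COc1cccc2c([C@H](CC(C)O)c3c(O)cccc3O)ccc(OC)c12
F11 | step 7 | (2S,4S)-4-(4,5-dimethoxynaphthalen-1-yl)-2-methylchroman-5-ol | COc1cccc2c([C@@H]3C[C@H](C)Oc4cccc(O)c43)ccc(OC)c12
A1 | alternative 1 | 4-[(2R,4R)-5-(benzyloxy)-2-methylchroman-4-yl]-8-methoxy-1-(triisopropylsilyloxy)-1,4-dihydro-1,4-epoxynaphthalene (both bridgehead diastereomers) | COc1cccc2c1C3(O[Si](C(C)C)(C(C)C)C(C)C)C=CC2([C@@H]4C[C@@H](C)Oc5cccc(OCc6ccccc6)c54)O3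
A2 | alternative 1 | {5-[(2R,4R)-5-(benzyloxy)-2-methylchroman-4-yl]furan-2-yl}oxy(triisopropyl)silane | CC(C)[Si](C(C)C)(C(C)C)Oc1ccc([C@@H]2C[C@@H](C)Oc3cccc(OCc4ccccc4)c32)o1
A3 | alternative 1 | 3-methoxybenzyne (1-methoxy-2,3-didehydrobenzene) | COC1=CC=CC#C1
A4 | alternative 2 | 5-[(2R,4S)-5-(benzyloxy)-2-methylchroman-4-yl]-8-methoxynaphthalen-1-yl acetate | CC(=O)Oc1cccc2c([C@@H]3C[C@@H](C)Oc4cccc(OCc5ccccc5)c43)ccc(OC)c12
A5 | alternative 2 | (E)-4-{2-[(2R,4S)-5-(benzyloxy)-2-methylchroman-4-yl]-5-methoxyphenyl}but-3-enoic acid | OC(=O)C/C=C/c1cc(OC)ccc1[C@@H]1C[C@@H](C)Oc2cccc(OCc3ccccc3)c21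
A6 | alternative 2 | (3Z)-4-{2-[(2R,4S)-5-(benzyloxy)-2-methylchroman-4-yl]-5-methoxyphenyl}buta-1,3-dien-1-one | O=C=C/C=C\c1cc(OC)ccc1[C@@H]1C[C@@H](C)Oc2cccc(OCc3ccccc3)c21
A7 | alternative 3 | (2R,4S)-5-(benzyloxy)-4-(4,5-dimethoxynaphthalen-1-yl)-2-[(1S,2R)-2-phenylcyclohexyloxy]chroman (2,4-cis) | COc1cccc2c([C@@H]3C[C@H](O[C@H]5CCCC[C@@H]5c5ccccc5)Oc4cccc(OCc6ccccc6)c43)ccc(OC)c12
A8 | alternative 3 | 3-(benzyloxy)benzyne (1-(benzyloxy)-2,3-didehydrobenzene) | C(OC1=CC=CC#C1)c1ccccc1
A9 | alternative 3 | 5-(benzyloxy)-6-[(4,5-dimethoxynaphthalen-1-yl)methylidene]cyclohexa-2,4-dien-1-one | COc1cccc2c(C=C3C(=O)C=CC=C3OCc3ccccc3)ccc(OC)c12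
A10 | alternative 3 | (1S,2R)-2-phenylcyclohexyl vinyl ether | C=CO[C@H]1CCCC[C@@H]1c1ccccc1
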